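**Retrosynthetic overview**
1. Melanocin F ⇒ the free phenol imidazole. The acid-labile aryl sulfate is installed last by O-sulfation.
2. Phenol imidazole ⇒ α-formamido ketone + NH3. The imidazole is the only ring built, and it is closed once, after the C4–C5 bond exists. Both benzene rings are bought.
3. α-Formamido ketone ⇒ C4–C5 bond between an acyl-anion equivalent (thiazolium-bound Breslow enaminol) and an N-formylimine. A C=O carbon is joined to a C=N carbon, and both are natively electrophilic. Either orientation of the coupling gives the same tautomeric imidazole.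
4. The acyl anion comes from catalytic decarboxylation of unprotected (4-hydroxyphenyl)pyruvic acid. The imine comes from the α-formamido sulfone made from (4-methoxyphenyl)acetaldehyde, formamide and TolSO2H.

Assumption: the target has no stereocentre (it is achiral and the two imidazole N–H tautomers interconvert), so no enantiomer has to be set; the stereocentre of racemic 3 and 7 disappears on aromatisation.

**Step 1**
Reactants: 1 (4-methoxyphenyl)acetaldehyde; 2 formamide
Product: 3 N-[2-(4-methoxyphenyl)-1-(4-methylbenzenesulfonyl)ethyl]formamide (racemic)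
Conditions: HCONH2 (2.5 equiv), Me3SiCl (1.1 equiv), MeCN/toluene 1:1, 50 °C, 4 h; then TolSO2H (1.5 equiv), 50 °C, 5 h; H2O/MTBE, 0 °C, filter
Reagents that add atoms: 4-methylbenzenesulfinic acid, Cc1ccc(S(=O)O)cc1
Why: Three-component Mannich-type α-amido sulfone synthesis, in which formamide condenses with the aldehyde under acid, the soft sulfinate sulfur captures the iminium carbon, Me3SiCl takes up the water and crystallisation of 3 drives the equilibrium (an enamide tautomer is re-protonated to the same iminium ion under these acidic conditions); the new stereocentre is racemic and is erased in step 2.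

**Step 2**
Reactants: 3 N-[2-(4-methoxyphenyl)-1-(4-methylbenzenesulfonyl)ethyl]formamide; 4 (4-hydroxyphenyl)pyruvic acid
Product: 8 p-{[5-(4-methoxybenzyl)-1H-imidazol-4-yl]methyl}phenol, via N-formylimine 5 (not isolated), via Breslow enaminol 6 (not isolated), via formamido ketone 7 (not isolated)
Conditions: 4 (1.5 equiv), 3-benzyl-5-(2-hydroxyethyl)-4-methyl-1,3-thiazol-3-ium chloride (20 mol %), Et3N (8 equiv), THF/DMF 4:1, N2 sweep, 50 °C, 3 added in portions over 2 h, then 10 h; then NH4OAc (15 equiv), AcOH/EtOH, reflux, 8 h
Reagents that add atoms: ammonium acetate, CC(=O)[O-].[NH4+]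
Why: Proposed new method: the thiazol-2-ylidene adds to the keto tautomer of 4 and the resulting 2-(1-carboxy-1-hydroxyalkyl)thiazolium zwitterion loses CO2 (fast in a low-polarity medium, as in thiamine-dependent decarboxylation) to give the nucleophilic acyl-anion equivalent 6, which attacks the electrophilic C=N carbon of 5, released slowly from 3 by Et3N so that capture can outrun imine-to-enamide tautomerisation, giving racemic 7, whose stereocentre vanishes when NH4OAc/AcOH closes the ring by Davidson-type cyclodehydration; the closest known reaction types are the thiazolium-catalysed aza-benzoin coupling of aldehydes with α-amido sulfones followed by one-pot imidazole formation, and the thiazolium-catalysed decarboxylative Stetter reaction of α-keto acids.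

**Step 3**
Reactants: 8 p-{[5-(4-methoxybenzyl)-1H-imidazol-4-yl]methyl}phenol
Product: 9 melanocin F, p-{[5-(4-methoxybenzyl)-1H-imidazol-4-yl]methyl}phenyl hydrogen sulfate (isolated as its imidazolium sulfate inner salt)
Conditions: SO3·pyridine (2 equiv), pyridine, 25 °C, 6 h; H2O, NaHCO3 to pH 7, 0→25 °C, 1 h; adjust to pH 5, C18 desalting (H2O→MeOH)
Reagents that add atoms: sulfur trioxide–pyridine complex, O=S(=O)([O-])[n+]1ccccc1
Why: Phenol O-sulfation with a sulfur trioxide–amine complex, mild enough to leave the anisole ring unsulfonated; an N-sulfonated imidazole, should it form, is a labile azolide that neutral water cleaves while the aryl sulfate monoester survives, and no stereocentre is involved.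

**Compound list**
1 | (4-methoxyphenyl)acetaldehyde | COc1ccc(CC=O)cc1 | starting material
2 | formamide | NC=O | starting material
3 | N-[2-(4-methoxyphenyl)-1-(4-methylbenzenesulfonyl)ethyl]formamide (racemic) | COc1ccc(CC(NC=O)S(=O)(=O)c2ccc(C)cc2)cc1 | intermediate
4 | (4-hydroxyphenyl)pyruvic acid, 3-(4-hydroxyphenyl)-2-oxopropanoic acid | OC(=O)C(=O)Cc1ccc(O)cc1 | starting material
5 | (E)-N-[2-(4-methoxyphenyl)ethylidene]formamide (not isolated) | COc1ccc(C/C=N/C=O)cc1 | intermediate
6 | Breslow enaminol, 4-{2-[3-benzyl-5-(2-hydroxyethyl)-4-methyl-1,3-thiazol-2(3H)-ylidene]-2-hydroxyethyl}phenol (not isolated, alkene geometry undefined) | OC(Cc1ccc(O)cc1)=C1SC(CCO)=C(C)N1Cc1ccccc1 | intermediate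
7 | N-[4-(4-hydroxyphenyl)-1-(4-methoxyphenyl)-3-oxobutan-2-yl]formamide (racemic, not isolated) | COc1ccc(CC(NC=O)C(=O)Cc2ccc(O)cc2)cc1 | intermediate
8 | p-{[5-(4-methoxybenzyl)-1H-imidazol-4-yl]methyl}phenol | COc1ccc(Cc2[nH]cnc2Cc2ccc(O)cc2)cc1 | intermediate
9 | melanocin F, p-{[5-(4-methoxybenzyl)-1H-imidazol-4-yl]methyl}phenyl hydrogen sulfate (achiral) | COc1ccc(Cc2[nH]cnc2Cc2ccc(OS(=O)(=O)O)cc2)cc1 | target

**Totals:** 3 steps in all; the longest linear sequence is 3 steps (1 → 3 → 8 → 9).

**Steps most likely to fail, most risky first**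

**Step 2.**
- Compound 4 rests largely as its enol, and its enolate could add to 5 in the normal-polarity Mannich sense.
- Imine 5 can slip to the conjugated styryl formamide.
- Enaminol 6 can be diverted into homo-acyloin products.

The fallback sets out from 3 and comes back at 8. It keeps a masked acyl anion but drops carbene catalysis. Compound 3 is dehydrated with POCl3/Et3N in THF at −5 °C to the substituted tosylmethyl isocyanide 1-[1-isocyano-2-(4-methoxyphenyl)ethanesulfonyl]-4-methylbenzene F1. Purchased [4-(benzyloxy)phenyl]acetaldehyde is stirred with NH3 (7 M in MeOH) to form 2-[4-(benzyloxy)phenyl]ethan-1-imine F2 in situ. The K2CO3-generated carbanion of F1 adds to this C=N bond, the nitrogen closes onto the isocyanide carbon and sulfinate is lost (van Leusen three-component imidazole synthesis). This gives 4-[4-(benzyloxy)benzyl]-5-(4-methoxybenzyl)-1H-imidazole F3. Hydrogenolysis (H2, Pd/C, MeOH) then gives 8.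

**Step 1.**
- Formamide is a weak N-nucleophile.
- Aldehyde 1 is acid-sensitive (aldol reaction, enamide formation), so 3 may not crystallise cleanly.

The fallback sets out from 1 and comes back at 8. It moves the C2 carbon to the end of the sequence. Compound 1, tert-butyl carbamate, TolSO2Na and HCO2H in MeOH/H2O at 25 °C give tert-butyl N-[2-(4-methoxyphenyl)-1-(4-methylbenzenesulfonyl)ethyl]carbamate F4. This compound class is well behaved for arylacetaldehydes. Under the first-stage conditions of step 2, Et3N releases tert-butyl (E)-N-[2-(4-methoxyphenyl)ethylidene]carbamate F5. Enaminol 6, generated from 4, captures F5 to give tert-butyl N-[4-(4-hydroxyphenyl)-1-(4-methoxyphenyl)-3-oxobutan-2-yl]carbamate F6. HCl in dioxane gives 3-amino-1-(4-hydroxyphenyl)-4-(4-methoxyphenyl)butan-2-one hydrochloride F7. Heating F7 with formamidine acetate in EtOH (amidine exchange, then cyclodehydration) delivers 8.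

**Step 3.**
- The imidazole nitrogen competes for SO3.
- The product is acid-labile.
- The inner salt must be separated from inorganic sulfate.

The fallback sets out from 8 and comes back at 9, using a latent sulfate that can be chromatographed. Phenolate-selective sulfur–fluoride exchange (SO2F2 balloon, Et3N, CH2Cl2, 25 °C) gives the neutral p-{[5-(4-methoxybenzyl)-1H-imidazol-4-yl]methyl}phenyl sulfurofluoridate F8, which is purified on silica. Cs2CO3 in ethylene glycol at 25 °C then converts the fluorosulfate into the sulfate monoester. Adjusting to pH 5 and C18 desalting give 9.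

**Further compounds**
F1 | step 2 | 1-[1-isocyano-2-(4-methoxyphenyl)ethanesulfonyl]-4-methylbenzene (racemic) | COc1ccc(CC([N+]#[C-])S(=O)(=O)c2ccc(C)cc2)cc1
F2 | step 2 | 2-[4-(benzyloxy)phenyl]ethan-1-imine | N=CCc1ccc(OCc2ccccc2)cc1
F3 | step 2 | 4-[4-(benzyloxy)benzyl]-5-(4-methoxybenzyl)-1H-imidazole | COc1ccc(Cc2[nH]cnc2Cc2ccc(OCc3ccccc3)cc2)cc1
F4 | step 1 | tert-butyl N-[2-(4-methoxyphenyl)-1-(4-methylbenzenesulfonyl)ethyl]carbamate (racemic) | COc1ccc(CC(NC(=O)OC(C)(C)C)S(=O)(=O)c2ccc(C)cc2)cc1
F5 | step 1 | tert-butyl (E)-N-[2-(4-methoxyphenyl)ethylidene]carbamate | COc1ccc(C/C=N/C(=O)OC(C)(C)C)cc1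
F6 | step 1 | tert-butyl N-[4-(4-hydroxyphenyl)-1-(4-methoxyphenyl)-3-oxobutan-2-yl]carbamate (racemic) | COc1ccc(CC(NC(=O)OC(C)(C)C)C(=O)Cc2ccc(O)cc2)cc1
F7 | step 1 | 3-amino-1-(4-hydroxyphenyl)-4-(4-methoxyphenyl)butan-2-one hydrochloride (racemic) | Cl.COc1ccc(CC(N)C(=O)Cc2ccc(O)cc2)cc1
F8 | step 3 | p-{[5-(4-methoxybenzyl)-1H-imidazol-4-yl]methyl}phenyl sulfurofluoridate | COc1ccc(Cc2[nH]cnc2Cc2ccc(OS(=O)(=O)F)cc2)cc1
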